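Whichever vessel you fill for this run, the thing to watch is how much D stands in it while it reacts, since the set-ups below share their charge and differ in the vessel.

| flask | D | G | remark | time |
|---|---|---|---|---|
| Friday's | 0.30 M | 0.0600 M | one stirred flow tank at steady state, fed with the mixture as stated, mean residence time 20 h |  |
| Monday's | 0.30 M | 0.0600 M | one stirred flow tank at steady state, fed with the mixture as stated, mean residence time 200 h |  |
| Sunday's | 0.30 M (fed, over 20.0 h) | 0.0600 M | all but D at the start; D goes in evenly over 20.0 h, the run ends at 20 h | 20 h |
| Saturday's | 0.30 M | 0.0600 M | everything together in a closed stirred flask, run for 20 h | 20 h |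

    D → Q (k1 = 0.287 h⁻¹)
    2 D → D2 (k2 = 0.822 M⁻¹ h⁻¹)
    D + D2 → D.D2 (k3 = 0.807 M⁻¹ h⁻¹)
    D2 → E (k4 = 0.0398 h⁻¹)
    D + G → D.G (k5 = 1.38 M⁻¹ h⁻¹)

- a species is counted by the D in it: one D2 or E counts as two
- a species is counted by the D in it: one D.D2 counts as three
- two of one species on the left: rate k times its square, two consumed each time
- the stated concentrations are those of everything mixed, before any reaction; amounts are the same in each set-up
- the feed brings no volume worth counting
- run time (Sunday's): 20 h

1. the set-up with the highest share of Q in all that became Q or D2 or D.D2 or E, at the outlet or at the end ("none" if the first two lie within 2 percentage points) (Friday's / Monday's / Sunday's / Saturday's / none)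
2. share of Q in all that became Q or D2 or D.D2 or E, at the outlet or at the end, Friday's
3. share of Q in all that became Q or D2 or D.D2 or E, at the outlet or at the end, Monday's
4. share of Q in all that became Q or D2 or D.D2 or E, at the outlet or at the end, Sunday's
5. share of Q in all that became Q or D2 or D.D2 or E, at the outlet or at the end, Saturday's

D goes to Q at a rate proportional to its concentration and to D2 at twice a rate proportional to its square, so the two draws are equal at one concentration, 0.175 M. I call this the crossover concentration, and at any D the share of these two draws that becomes Q (the instantaneous selectivity) is one over one plus D divided by it, so each decade of D below the crossover takes a decade off the dimer's draw relative to Q's.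

With Q's step taken as the sole sink of D in Monday's tank, D would stand at 0.00514 M, which is 1.53 decades under the crossover and gives, by the crossover, a share of 97.1%. But G takes D too: held at its full 0.0600 M, which overstates it, G draws 0.0828 h⁻¹ against 0.287 h⁻¹ for Q, and then Monday's D drops to 0.00400 M and the share rises to 97.8%, so this doubt moves the answer by 0.70 percentage points. A harder doubt is that D also adds to D2, which the crossover does not count, but in Monday's tank a D2 meets D at 0.00415 h⁻¹ and goes to E at 0.0398 h⁻¹, so the addition runs slower than the step to E, and I keep Monday's share between those two figures.

Saturday's flask opens at 0.30 M, above the crossover, with a share of 36.8%. That holds for the start, though, and averaged over a fall of D to nothing, counting these two draws, the share is the crossover over the charge, times the logarithm of one plus the charge over the crossover, which gives 58.2%, still less than Monday's. Leaving the dimer's draw aside and holding G at its full 0.0600 M, I put D in Friday's tank at 0.0357 M, for a share of 83.0%, and Sunday's D, fed at 0.0150 M h⁻¹, near 0.0523 M if Q's step is its sole sink; both estimates stand higher than Monday's, so I choose Monday's.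

The forecast also names Monday's, with 97.4% there, 82.1% for Friday's, 81% for Sunday's and 57% for Saturday's, holding that “whichever set-up holds D lowest wins”; my own 83.0% for Friday's and 58.2% for Saturday's lie above its values.

The simulation gives Monday's as best, at 97.4%, higher than 82.2% for Friday's, 82.3% for Sunday's and 55.0% for Saturday's, so the forecast stands. D in Monday's tank reads 0.00445 M, which is 1.59 decades under the crossover concentration, and that is the reading to watch when you repeat the run. Friday's tank reads 0.0339 M, a ratio of 0.194 to the same 0.175 M, so the crossover gives 83.8% there, where Friday's tank returns 82.2%.

(The numbers come from no measurement, and the outcome is calculated.)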